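**Remarks on the chemistry.** The ring is numbered C1 (carries the C7 methylene), C2 (H), C3 (OH), C4 (O-sulfate), C5 (Br), C6 (Br); O3, O4 and O7 are the oxygens on C3, C4 and C7. The target is taken as the free bis(hydrogen sulfate) as drawn; its dipotassium salt 11 is the form that is purified and stored, and the acid is released from it in the last step. The phenol that enters the persulfate oxidation carries O7 as a triisopropylsilyl ether instead of a free hydroxyl. The carbon skeleton and the bond formed are those of the free diol; the silyl group is there to shield C2, to protect the benzylic alcohol from oxidation, and to come off without acid.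

## Structural features

The target is one benzene ring with five of its six carbons substituted: C1 bears the C7 methylene as an alkyl hydrogen sulfate, C3 a free phenol, C4 an aryl hydrogen sulfate, C5 and C6 bromine, and only C2 keeps its hydrogen. There is no stereocenter and no second ring, so the problem is entirely one of placing and telling apart substituents on a crowded arene. O3 and O4 are neighbours of almost equal character, yet one must be sulfated and the other left free, and O7 must be sulfated as well. The fragile groups are:
- the aryl sulfate monoester, which is stable to alkali, cleaved by acid and self-destructive as the free acid;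
- the benzylic sulfate, a leaving group on an activated carbon;
- the two aryl C–Br bonds, which exclude hydrogenolysis, halogen–metal exchange and zerovalent palladium.

A further constraint is that O3 is meta to the C5 bromine and meta to the C1 carbon substituent, a relation that electrophilic bromination of a phenol cannot produce. The key step uses the C3 phenolate, whose para carbon C6 is blocked by bromine. Its carbon nucleophilicity can then emerge only at an ortho carbon, and attack of C4 on peroxodisulfate forms C4–O with the sulfate already on that oxygen, so O3 and O4 are differentiated at the moment O4 arrives.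

## Logic of the disconnections

**12 from 11.** No skeletal bond is cut; two O–H bonds are exchanged for potassium sulfonate-type ion pairs. The acid form catalyses hydrolysis of its own aryl sulfate, so all purification is placed at the salt stage. The forward step must therefore be a cold, fast proton exchange with no excess acid.

**11 from 10.** The O7–S bond is cut. The benzylic sulfate is the group most open to displacement and solvolysis, so it goes in last, after the long alkaline oxidation and the fluoride step. This reduces the target to a monosulfated diol. The forward step must sulfate O7 and leave O3 alone.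

**10 from 9.** The O7–Si bond is cut. No simplification of the skeleton is gained; the silyl ether is the temporary group the oxidation needs. Its removal must avoid acid because of the aryl sulfate, which is why a fluoride-labile group was chosen.

**9 from 6 and 7.** The C4–O bond is cut, with the sulfate leaving on the oxygen. This is the strategic cut: the oxygen comes from 7 already sulfated, so a catechol with two free hydroxyls never has to be differentiated. The gain is a simple monophenol. The forward step must make the phenolate react through C4 and not through C2, and the O7 group of 6 must both bias that choice and survive aqueous alkali and oxidant.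

**6 from 3 and 4, through 5.** The C3–O bond is traced back to C3–B and then to C3–H. C3 is the only ring C–H of 3 with no ortho neighbour, so a sterically governed C–H borylation picks it. Electrophilic substitution could not place oxygen there relative to the bromines. The gain is a 1,2,3-trisubstituted benzene. The catalyst must leave two C–Br bonds alone, and the oxidation of 5 must spare the silyl ether.

**3 from 2.** The O7–Si bond is cut. The silyl group is installed before the phenol exists, so there is never a second hydroxyl competing for the silylating agent.

**2 from 1.** The oxidation level of C7 is raised to the acid, which is commercial. Reduction is placed first, when no sulfate, phenol or silyl group is present; it only needs a hydride source that spares aryl bromides.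

## Other disconnections considered

**Alternative 1:** The cut is the C1–C2 ring bond, and the whole benzene ring is traced back to a furan. In the forward sense, methyl 5-acetyl-3,4-dibromofuran-2-carboxylate A1 would be oxidised at an anode in an alcohol to its 2,5-dialkoxy-2,5-dihydro derivative. Aqueous acid would then open it to a Z-dibromoalkene flanked by a 1,2-diketone and an α-keto ester. The enol of the methyl ketone would add to the keto ester carbonyl to close the six-membered ring, water would be lost to give an ortho-quinone, and a mild reductant would deliver methyl 2,3-dibromo-4,5-dihydroxybenzoate A2.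
- In its favour: every ring position is fixed by the connectivity of A1. The bromines cannot end anywhere but C5 and C6, and no site selectivity on an arene is involved. On this point it is better than the chosen plan, which rests on a steric bias between C4 and C2.
- Against it: A1 carries two acyl groups and two bromines, so its oxidation potential should lie close to that of the solvent, and cathodic loss of bromine is a risk in an undivided cell. The open-chain intermediate has four electrophilic carbonyls and other ways to cyclise or hydrate. The dibromo ortho-quinone is a strong Michael acceptor. A1 is not a catalogue compound.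
- The decisive weakness is that A2 has O3 and O4 both free. The differentiation that the persulfate step supplies in the bond-forming event would have to be solved afterwards with protecting groups, alongside ester reduction and two sulfations.
- Comparison: this route builds the ring while the chosen one decorates an existing ring; its mechanism is an electron-transfer and condensation cascade against one polar oxygen transfer. In step count it should be clearly longer once the preparation of A1 and the oxygen differentiation are included.

**Alternative 2:** The cuts are C1–C7 and C6–Br, made in one flask. The precursor would be 3-bromo-4-[(4-methoxybenzyl)oxy]-5-(triisopropylsilyloxy)phenyl 4-chlorobenzenesulfonate A3. A hindered magnesium amide would deprotonate C6, between the sulfonate and the bromine, and loss of sulfonate would give the aryne across C1–C6. An (alkoxysilyl)methyl Grignard reagent would add at C1, away from the bromine, and the aryl–magnesium bond left at C6 would be quenched with a positive-bromine donor. The product would be [2,3-dibromo-4-(4-methoxybenzyloxy)-5-(triisopropylsilyloxy)benzyl](isopropoxy)dimethylsilane A4.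
- In its favour: O3 and O4 carry orthogonal protecting groups from the start, so sulfation of O4 would be unambiguous; here it is better than the chosen plan. Two bonds form in one operation, which equals or exceeds the bond count of the persulfate step. The regiochemistry of the aryne addition is controlled by the inductive pull of the C5 bromine.
- Against it: A3 needs a multi-step preparation with three different oxygen substituents. The C6 aryl–magnesium intermediate sits next to the C5 bromine and can eliminate to a second aryne if warmed. Metalation at C2 competes.
- After the key step the route still needs oxidative cleavage of the C7–Si bond, two deprotections and two sulfations in a fixed order.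
- Comparison: this is low-temperature organometallic chemistry that must all precede any sulfate, against an aqueous oxidation that tolerates the sulfate it creates. The step count should be well above seven.

**Alternative 3:** The cuts are the C3–O and C4–O bonds together. Whole cells expressing toluene dioxygenase would add both oxygens of dioxygen across the ring edge next to a bromine of 1,2-dibromobenzene A5 and give (1S,2S)-3,4-dibromocyclohexa-3,5-diene-1,2-diol A6. Dehydrogenation would then lead to 3,4-dibromobenzene-1,2-diol A7.
- In its favour: one aerobic, aqueous step from a bulk arene sets both C–O bonds with full positional control next to the bromines. On the regiochemistry of oxygenation it is better than the chosen plan, and in mildness it is its equal.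
- Against it: two stereocenters are made only to be erased on aromatisation, so the enantioselectivity of the enzyme buys nothing for an achiral target.
- A7 lacks C7, which would have to be attached at the carbon para to O4 and ortho to bromine, in competition with the carbon ortho to O3.
- O3 and O4 again emerge undifferentiated, and fermentation equipment is needed.
- Comparison: the chosen plan carries C7 from the start and introduces O4 already sulfated. The biocatalytic plan would need aromatisation, formylation, reduction, oxygen differentiation and two sulfations after its key step, so it should be longer.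

Key step: step 4

## Route

**Step 1**
Reactants: 1 2,3-dibromobenzoic acid
Product: 2 (2,3-dibromophenyl)methanol
Conditions: BH3·SMe2, THF, 0 °C → 50 °C; then MeOH, aqueous work-up
Reagents that add atoms: none
Why: Borane reduction of a carboxylic acid proceeds through an acyloxyborane and is selective for the acid; as an electrophilic hydride source it should leave both aryl C–Br bonds intact.

**Step 2**
Reactants: 2 (2,3-dibromophenyl)methanol
Product: 3 [(2,3-dibromobenzyl)oxy]tri(propan-2-yl)silane
Conditions: i-Pr3SiCl, imidazole, DMF, rt
Reagents that add atoms: chlorotri(propan-2-yl)silane, CC(C)[Si](Cl)(C(C)C)C(C)C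
Why: Imidazole-assisted silylation of a primary alcohol; the triisopropylsilyl ether resists alkali and peroxide, leaves with fluoride under non-acidic conditions, and puts a large group next to C2.

**Step 3**
Reactants: 3 [(2,3-dibromobenzyl)oxy]tri(propan-2-yl)silane; 4 bis(pinacolato)diboron
Product: 6 3,4-dibromo-5-{[tri(propan-2-yl)silyl]oxymethyl}phenol, via aryl pinacol boronate 5 (not isolated)
Conditions: [Ir(OMe)(cod)]2 (1.5 mol %), 4,4'-di-tert-butyl-2,2'-bipyridine (3 mol %), THF, 80 °C; then aq. NaOH, 30% H2O2, 0 °C → rt
Reagents that add atoms: hydrogen peroxide, OO (the phenolic oxygen of 6); the boryl group of intermediate 5 comes from reactant 4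
Why: Iridium-catalysed aromatic C–H borylation is governed by sterics, and of the three ring hydrogens only the one meta to both flanking groups has no ortho substituent; the trivalent iridium tris(boryl) catalyst should not insert into aryl C–Br bonds. Alkaline peroxide then converts C–B into C–O at the same carbon by 1,2-migration of the aryl group from boron to oxygen, a well-used one-flask borylation–oxidation sequence.

**Step 4**
Reactants: 6 3,4-dibromo-5-{[tri(propan-2-yl)silyl]oxymethyl}phenol; 7 potassium peroxodisulfate
Product: 9 potassium 2,3-dibromo-6-hydroxy-4-{[tri(propan-2-yl)silyl]oxymethyl}phenyl sulfate, via dienone sulfate 8 (not isolated)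
Conditions: K2S2O8 (1.1 equiv, added slowly), KOH (3 equiv), H2O/pyridine, 0 → 20 °C, N2, dark; then CO2 to pH 8, recovery of 6 by extraction, C18 (H2O/MeOH)
Reagents that add atoms: potassium peroxodisulfate 7, [K+].[K+].[O-]S(=O)(=O)OOS(=O)(=O)[O-]; potassium hydroxide, [K+].[OH-] (counter-ion)
Why: In alkali 6 is a phenolate whose para carbon C6 bears bromine, so it reacts as a carbon nucleophile through an ortho carbon: C4 attacks a peroxide oxygen of 7 in a displacement at oxygen that expels sulfate and forms the one new bond, C4–O, while the O–S bond of the aryl sulfate arrives ready-made. The dienone 8 formed in this way enolises at once in base to the phenolate of 9, so its transient sp3 carbon leaves no stereocenter, and no ring is closed. The closest known reaction is the Elbs persulfate oxidation in its ortho mode, the course taken by para-substituted phenols and in general a less efficient one than para attack. The step needs C4 to win over C2 and over ipso attack at C6: C2 lies next to the silyloxymethyl group, whose bulky arm is turned toward C2 by the C6 bromine on the other side of C1, whereas C4 has only a bromine as neighbour, and attack at C6 would give a dienone that cannot rearomatise by loss of a proton. The silyl ether also removes the free benzylic alcohol, the group most easily oxidised by stray sulfate radical anion. The aryl sulfate monoester and the primary silyl ether should both tolerate cold aqueous alkali, and the ortho-sulfated phenolate of 9 is less electron-rich than that of 6, which slows a second oxidation when 7 is not in excess. Conversion is expected to be partial, so unreacted 6 is recovered at pH 8 and recycled.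

**Step 5**
Reactants: 9 potassium 2,3-dibromo-6-hydroxy-4-{[tri(propan-2-yl)silyl]oxymethyl}phenyl sulfate
Product: 10 potassium 2,3-dibromo-6-hydroxy-4-(hydroxymethyl)phenyl sulfate
Conditions: Bu4NF, AcOH (1:1), THF, 0 °C → rt; then cation exchange (K+ form), C18 (H2O/MeOH)
Reagents that add atoms: none
Why: Fluoride-mediated desilylation, driven by the strength of the Si–F bond; buffering with acetic acid keeps the medium near neutral, where an aryl sulfate monoester anion is inert, and the exchange step restores potassium as the only counter-ion.

**Step 6**
Reactants: 10 potassium 2,3-dibromo-6-hydroxy-4-(hydroxymethyl)phenyl sulfate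
Product: 11 dipotassium 2,3-dibromo-6-hydroxy-4-[(sulfonatooxy)methyl]phenyl sulfate
Conditions: SO3·pyridine (1.3 equiv), DMF, −10 → 0 °C; then aq. KOH to pH 8, C18 or Sephadex LH-20 (H2O/MeOH)
Reagents that add atoms: sulfur trioxide–pyridine complex, O=S(=O)([O-])[n+]1ccccc1; potassium hydroxide, [K+].[OH-]
Why: O-Sulfation by transfer of sulfur trioxide from its pyridine complex; the primary benzylic hydroxyl is the more nucleophilic oxygen, while the C3 phenol is hindered and deactivated by the neighbouring sulfate and stays un-ionised without a strong base, so a small excess at low temperature should stop at O7. Neutralisation with KOH fixes both sulfates as potassium salts, which can be desalted in water.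

**Step 7**
Reactants: 11 dipotassium 2,3-dibromo-6-hydroxy-4-[(sulfonatooxy)methyl]phenyl sulfate
Product: 12 2,3-dibromo-5-hydroxy-4-(sulfooxy)benzyl hydrogen sulfate
Conditions: sulfonic acid resin (H+ form), H2O, 0–4 °C; immediate freeze-drying
Reagents that add atoms: none
Why: Cation exchange on a strongly acidic resin replaces potassium by protons without adding a soluble acid; it is run cold and dilute and the eluate is frozen at once because the acid form promotes hydrolysis of its own aryl sulfate.

## Compound list

1 | 2,3-dibromobenzoic acid | OC(=O)c1cccc(Br)c1Br | starting material
2 | (2,3-dibromophenyl)methanol | OCc1cccc(Br)c1Br | intermediate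
3 | [(2,3-dibromobenzyl)oxy]tri(propan-2-yl)silane | CC(C)[Si](OCc1cccc(Br)c1Br)(C(C)C)C(C)C | intermediate
4 | bis(pinacolato)diboron | CC1(C)OB(OC1(C)C)B1OC(C)(C)C(C)(C)O1 | starting material
5 | 2-(3,4-dibromo-5-{[tri(propan-2-yl)silyl]oxymethyl}phenyl)-4,4,5,5-tetramethyl-1,3,2-dioxaborolane | CC(C)[Si](OCc1cc(B2OC(C)(C)C(C)(C)O2)cc(Br)c1Br)(C(C)C)C(C)C | intermediate (not isolated)
6 | 3,4-dibromo-5-{[tri(propan-2-yl)silyl]oxymethyl}phenol | CC(C)[Si](OCc1cc(O)cc(Br)c1Br)(C(C)C)C(C)C | intermediate
7 | potassium peroxodisulfate | [K+].[K+].[O-]S(=O)(=O)OOS(=O)(=O)[O-] | starting material
8 | potassium 2,3-dibromo-6-oxo-4-{[tri(propan-2-yl)silyl]oxymethyl}cyclohexa-2,4-dien-1-yl sulfate (racemic, transient) | [K+].[O-]S(=O)(=O)OC1C(=O)C=C(CO[Si](C(C)C)(C(C)C)C(C)C)C(Br)=C1Br | intermediate (not isolated)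
9 | potassium 2,3-dibromo-6-hydroxy-4-{[tri(propan-2-yl)silyl]oxymethyl}phenyl sulfate | CC(C)[Si](OCc1cc(O)c(OS(=O)(=O)[O-])c(Br)c1Br)(C(C)C)C(C)C.[K+] | intermediate
10 | potassium 2,3-dibromo-6-hydroxy-4-(hydroxymethyl)phenyl sulfate | OCc1cc(O)c(OS(=O)(=O)[O-])c(Br)c1Br.[K+] | intermediate
11 | dipotassium 2,3-dibromo-6-hydroxy-4-[(sulfonatooxy)methyl]phenyl sulfate | [K+].[K+].[O-]S(=O)(=O)OCc1cc(O)c(OS(=O)(=O)[O-])c(Br)c1Br | intermediate
12 | 2,3-dibromo-5-hydroxy-4-(sulfooxy)benzyl hydrogen sulfate | O=S(=O)(O)OCc1cc(O)c(OS(=O)(=O)O)c(Br)c1Br | target

## Step count and risk

Total step count: 7. Longest linear sequence: 7 steps, from 1 to 12 (4 and 7 enter as reagents). Steps 1, 2 and 5 are routine.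

**Step 4 (key step).** The most likely failure is poor discrimination between the two ortho carbons, so that oxygen enters at C2 as well as at C4. Low conversion is also likely, because peroxodisulfate is lost to radical chain decomposition and to over-oxidation of phenolate into polymeric material. A smaller risk is attack at the bromine-bearing para carbon with loss of bromide.
The fallback sets out from 6 and returns at 9.
- Magnesium-phenoxide-directed ortho-formylation (MgCl2, Et3N, paraformaldehyde, MeCN, reflux) would give 2,3-dibromo-6-hydroxy-4-{[tri(propan-2-yl)silyl]oxymethyl}benzaldehyde F1. This is a neutral compound, so any isomer formylated at C2 can be removed on silica.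
- Dakin oxidation (H2O2, aq. NaOH, THF, 0 °C) would turn the formyl group into a hydroxyl through the aryl formate and give 3,4-dibromo-5-{[tri(propan-2-yl)silyl]oxymethyl}benzene-1,2-diol F2.
- Sulfation of the mono-phenoxide (K2CO3, 1 equiv; SO3·NMe3, DMF, 0 °C) is expected at O4, the more acidic oxygen because of its ortho bromine, and would lead back to 9.
- This path gives up the built-in oxygen differentiation for an acidity-based one and costs two extra steps.

**Step 6.** Chemoselectivity may be lost, with sulfur trioxide also transferred to O3, or sulfation of O7 may be incomplete if the reagent is held back to protect O3.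
The fallback sets out from 10 and returns at 11.
- Acetylation in cold aqueous alkali (Ac2O, aq. KHCO3/KOH, pH 9, 0 °C) acylates the phenoxide and not the alcohol. It would give potassium 6-(acetyloxy)-2,3-dibromo-4-(hydroxymethyl)phenyl sulfate F3.
- An excess of SO3·pyridine in DMF, then KOH to pH 8, would sulfate the only free hydroxyl and give dipotassium 6-(acetyloxy)-2,3-dibromo-4-[(sulfonatooxy)methyl]phenyl sulfate F4.
- Brief treatment with aq. KOH (pH 11–12, rt) would cleave the aryl acetate, which both sulfates should tolerate, and give 11.

**Step 7.** The acid form can hydrolyse its aryl sulfate and solvolyse its benzylic sulfate under its own acidity, above all during concentration or on prolonged contact with the resin.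
The fallback sets out from 11 and returns at 12.
- Addition of BaCl2 to a concentrated aqueous solution of 11, followed by ethanol, should precipitate barium 2,3-dibromo-6-hydroxy-4-[(sulfonatooxy)methyl]phenyl sulfate F5 free of potassium.
- F5 is suspended in ice-cold water and treated with exactly one equivalent of dilute H2SO4. BaSO4 precipitates and 12 stays in solution with no excess acid; the filtrate is frozen and freeze-dried, or used as a cold solution.

**Step 3.** The silyl ether arene is less electron-poor than an ester, so C–H activation may be slow. In the one-flask oxidation, residual boron hydrides consume peroxide and part of the silyl ether may be lost.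
The fallback sets out from 1 and returns at 6. It oxygenates at the ester oxidation level and reduces and protects afterwards.
- Fischer esterification (MeOH, H2SO4, reflux) gives methyl 2,3-dibromobenzoate F6.
- Borylation under the same iridium catalysis gives methyl 2,3-dibromo-5-(4,4,5,5-tetramethyl-1,3,2-dioxaborolan-2-yl)benzoate F7, which is isolated.
- Oxidation (H2O2, aq. NaOH, THF, 0 °C) gives methyl 2,3-dibromo-5-hydroxybenzoate F8.
- Reduction with i-Bu2AlH (CH2Cl2, −78 → 0 °C) gives 2,3-dibromo-5-hydroxybenzyl alcohol F9.
- Silylation of both hydroxyls (i-Pr3SiCl, imidazole, DMF) gives [3,4-dibromo-5-({[tri(propan-2-yl)silyl]oxy}methyl)phenoxy]tri(propan-2-yl)silane F10.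
- Selective cleavage of the aryl silyl ether (K2CO3, MeOH/H2O, rt), which is far more base-labile than the alkyl one, then gives 6.

## Further compounds

F1 | step 4 | 2,3-dibromo-6-hydroxy-4-{[tri(propan-2-yl)silyl]oxymethyl}benzaldehyde | CC(C)[Si](OCc1cc(O)c(C=O)c(Br)c1Br)(C(C)C)C(C)C
F2 | step 4 | 3,4-dibromo-5-{[tri(propan-2-yl)silyl]oxymethyl}benzene-1,2-diol | CC(C)[Si](OCc1cc(O)c(O)c(Br)c1Br)(C(C)C)C(C)C
F3 | step 6 | potassium 6-(acetyloxy)-2,3-dibromo-4-(hydroxymethyl)phenyl sulfate | CC(=O)Oc1cc(CO)c(Br)c(Br)c1OS(=O)(=O)[O-].[K+]
F4 | step 6 | dipotassium 6-(acetyloxy)-2,3-dibromo-4-[(sulfonatooxy)methyl]phenyl sulfate | CC(=O)Oc1cc(COS(=O)(=O)[O-])c(Br)c(Br)c1OS(=O)(=O)[O-].[K+].[K+]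
F5 | step 7 | barium 2,3-dibromo-6-hydroxy-4-[(sulfonatooxy)methyl]phenyl sulfate | [Ba+2].[O-]S(=O)(=O)OCc1cc(O)c(OS(=O)(=O)[O-])c(Br)c1Br
F6 | step 3 | methyl 2,3-dibromobenzoate | COC(=O)c1cccc(Br)c1Br
F7 | step 3 | methyl 2,3-dibromo-5-(4,4,5,5-tetramethyl-1,3,2-dioxaborolan-2-yl)benzoate | COC(=O)c1cc(B2OC(C)(C)C(C)(C)O2)cc(Br)c1Br
F8 | step 3 | methyl 2,3-dibromo-5-hydroxybenzoate | COC(=O)c1cc(O)cc(Br)c1Br
F9 | step 3 | 2,3-dibromo-5-hydroxybenzyl alcohol | OCc1cc(O)cc(Br)c1Br
F10 | step 3 | [3,4-dibromo-5-({[tri(propan-2-yl)silyl]oxy}methyl)phenoxy]tri(propan-2-yl)silane | CC(C)[Si](OCc1cc(O[Si](C(C)C)(C(C)C)C(C)C)cc(Br)c1Br)(C(C)C)C(C)C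
A1 | alternative 1 | methyl 5-acetyl-3,4-dibromofuran-2-carboxylate | COC(=O)c1oc(C(C)=O)c(Br)c1Br
A2 | alternative 1 | methyl 2,3-dibromo-4,5-dihydroxybenzoate | COC(=O)c1cc(O)c(O)c(Br)c1Br
A3 | alternative 2 | 3-bromo-4-[(4-methoxybenzyl)oxy]-5-(triisopropylsilyloxy)phenyl 4-chlorobenzenesulfonate | COc1ccc(COc2c(Br)cc(OS(=O)(=O)c3ccc(Cl)cc3)cc2O[Si](C(C)C)(C(C)C)C(C)C)cc1
A4 | alternative 2 | [2,3-dibromo-4-(4-methoxybenzyloxy)-5-(triisopropylsilyloxy)benzyl](isopropoxy)dimethylsilane | CC(C)O[Si](C)(C)Cc1cc(O[Si](C(C)C)(C(C)C)C(C)C)c(OCc2ccc(OC)cc2)c(Br)c1Br
A5 | alternative 3 | 1,2-dibromobenzene | Brc1ccccc1Br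
A6 | alternative 3 | (1S,2S)-3,4-dibromocyclohexa-3,5-diene-1,2-diol | O[C@H]1C=CC(Br)=C(Br)[C@H]1O
A7 | alternative 3 | 3,4-dibromobenzene-1,2-diol | Oc1ccc(Br)c(Br)c1O
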